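Retrosynthesis: the two bonds from ring B to its bridging CH2 groups are cut first (A–B bridge, then B–C bridge), then the aryl–acyl bonds of the butyryl groups on rings C and D, and last three C–C bonds of ring D itself.
Ring D is a fully substituted benzene with oxygen on C-1, C-3 and C-5 and three unlike carbon groups (bridging CH2, CH3, butyryl) on C-2, C-4 and C-6. Its three C–O carbons correspond to a ketene carbonyl, a siloxyalkyne carbon and an enol ether carbon, so the ring can be built from a cyclobutenone and an ynol ether that already carries the C–D methylene and ring C.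
Forward: rings B and C come from purchased arenes and ring D is closed in step 4. Rings C and D are then butyrylated and freed from their ethers, ring B is joined through a one-carbon iminium unit, and ring A (from dearomatising gem-dimethylation of butyrylphloroglucinol) is joined last in the same way.
The target is achiral and has no stereogenic double bond, so no stereochemistry has to be set. Regiochemistry comes from the polarity of the ynol ether (ring D) and from the single kind of free carbon in each later coupling partner.
Key step: step 4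

Assumption: ring A (compounds 24–27) is written as the enol tautomer of the target SMILES; its tautomers interconvert freely and carry no stereochemical information.

Step 1
Reactants: 1 2-(2,4,6-trimethoxyphenyl)acetic acid
Product: 2 methyl 2-(2,4,6-trimethoxyphenyl)acetate
Conditions: MeOH, H2SO4 (cat.), reflux
Reagents that add atoms: methanol, SMILES CO
Why: Fischer esterification of an unhindered arylacetic acid is routine and supplies the acyl donor needed for the ynolate synthesis.

Step 2
Reactants: 2 methyl 2-(2,4,6-trimethoxyphenyl)acetate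
Product: 5 triisopropyl{[3-(2,4,6-trimethoxyphenyl)prop-1-yn-1-yl]oxy}silane, via lithium dibromoenolate 3 (not isolated), via lithium ynolate 4 (not isolated)
Conditions: CH2Br2, lithium 2,2,6,6-tetramethylpiperidide, THF, −78 °C; LiN(SiMe3)2, −78 → −20 °C; n-BuLi, −78 °C → rt; TIPSCl, −78 °C → rt
Reagents that add atoms: dibromomethane, SMILES BrCBr; triisopropylsilyl chloride, SMILES CC(C)[Si](Cl)(C(C)C)C(C)C
Why: Kowalski ester homologation stopped at the ynolate: LiCHBr2 should add to the ester carbonyl at −78 °C faster than it enolises this electron-rich, doubly ortho-substituted arylacetate, bromine–lithium exchange on 3 triggers the 1,2-shift of the arylmethyl group that gives 4, and the bulky chlorosilane silylates 4 on oxygen rather than on carbon.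

Step 3
Reactants: 6 1-ethoxyprop-1-yne; 7 acetyl chloride
Product: 9 3-ethoxy-2-methylcyclobut-2-en-1-one, via ketene 8 (not isolated)
Conditions: Et3N, Et2O, 0 °C → rt, slow addition of 7
Reagents that add atoms: none
Why: Thermal ketene–ynol ether [2+2] cycloaddition: ketene released slowly by dehydrochlorination is attacked at its carbonyl carbon by the methyl-bearing, nucleophilic alkyne carbon of 6, which places CH3 on C-2 and OEt on C-3 of the cyclobutenone.

Step 4
Reactants: 5 triisopropyl{[3-(2,4,6-trimethoxyphenyl)prop-1-yn-1-yl]oxy}silane; 9 3-ethoxy-2-methylcyclobut-2-en-1-one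
Product: 14 5-ethoxy-4-methyl-3-(triisopropylsilyloxy)-2-(2,4,6-trimethoxybenzyl)phenol, via vinylketene 10 (not isolated), via cyclobutenone adduct 11 (not isolated), via dienylketene 12 (not isolated), via cyclohexadienone 13 (not isolated)
Conditions: 5 (1.1 equiv), 9 (1.0 equiv), PhMe (about 0.5 M), sealed tube, 80 °C then 120 °C
Reagents that add atoms: none
Why: On heating, 9 breaks its C-1–C-4 bond in a four-electron electrocyclic opening to vinylketene 10, and the benzyl-bearing alkyne carbon of 5 attacks the ketene carbonyl carbon in a [2+2] cycloaddition that makes two C–C bonds and gives the 4-vinylcyclobutenone 11. A second four-electron opening turns 11 into dienylketene 12, and ring D then closes by a thermal six-electron (disrotatory) electrocyclisation of the terminal CH2 onto the ketene carbon, the third C–C bond, to give dienone 13, which tautomerises irreversibly to phenol 14. The closest known reaction type is the Danheiser benzannulation of cyclobutenones with triisopropylsiloxyalkynes, which delivers monosilylated resorcinols and, from 3-oxygenated cyclobutenones, phloroglucinol derivatives. No stereocentre has to be controlled, because the quaternary carbon of racemic 11 becomes planar again in 12. The one selectivity required is the orientation of the [2+2] step, and it is secured by the oxygen lone pair of the ynol ether, which makes the carbon beta to oxygen the donor site and lets the siloxy carbon carry the developing positive charge; OH, OTIPS and OEt therefore end on alternate carbons, with CH2Ar between OH and OTIPS, CH3 between OTIPS and OEt, and H between OEt and OH. The small excess of 5 limits esterification of phenol 14 by unconsumed 10.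

Step 5
Reactants: 14 5-ethoxy-4-methyl-3-(triisopropylsilyloxy)-2-(2,4,6-trimethoxybenzyl)phenol
Product: 15 5-ethoxy-4-methyl-2-(2,4,6-trimethoxybenzyl)benzene-1,3-diol
Conditions: TBAF, AcOH, THF, 0 °C, argon
Reagents that add atoms: none
Why: Fluoride-induced cleavage of an aryl silyl ether leaves the alkyl ethers untouched, and the acetic acid buffer keeps the oxidation-prone resorcinol from standing as its phenoxide.

Step 6
Reactants: 15 5-ethoxy-4-methyl-2-(2,4,6-trimethoxybenzyl)benzene-1,3-diol
Product: 17 1-[3-(3-butanoyl-2,4,6-trimethoxybenzyl)-6-ethoxy-2,4-dihydroxy-5-methylphenyl]butan-1-one, via ring D monoketone 16 (not isolated)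
Conditions: n-PrCOCl (2.3 equiv), TiCl4 (4 equiv), CH2Cl2, −30 → 0 °C; aq HCl work-up
Reagents that add atoms: butanoyl chloride, SMILES CCCC(=O)Cl
Why: Friedel–Crafts acylation under TiCl4: ring D has one free carbon, ortho to a titanium phenolate that directs the acylium ion there, ring C has two equivalent free carbons of which only one should react because the first TiCl4-bound ketone deactivates the ring, and the low temperature keeps ipso-protonation of the acid-sensitive diarylmethane slower than acylation.

Step 7
Reactants: 17 1-[3-(3-butanoyl-2,4,6-trimethoxybenzyl)-6-ethoxy-2,4-dihydroxy-5-methylphenyl]butan-1-one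
Product: 18 1-[3-(3-butanoyl-2,4,6-trihydroxybenzyl)-2,4,6-trihydroxy-5-methylphenyl]butan-1-one (free rings C–D dimer)
Conditions: BBr3 (excess), CH2Cl2, −78 °C → rt; ice-water
Reagents that add atoms: none
Why: Lewis-acid cleavage of aryl alkyl ethers with BBr3, assisted by chelation to the ketones for the three ortho alkoxy groups, should free all four masked phenols, while the boron-chelated acyl groups make both rings too electron-poor for retro-Friedel–Crafts loss of the methylene bridge.

Step 8
Reactants: 18 free rings C–D dimer; 19 1-(2,4,6-trihydroxyphenyl)butan-1-one (butyrylphloroglucinol)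
Product: 22 rings B–C–D trimer (ring B = 3-substituted butyrylphloroglucinol that keeps one free aromatic CH), via Mannich base hydroiodide 20 (not isolated), via ortho-quinone methide 21 (not isolated)
Conditions: 18, CH2=NMe2+ I− (1.0 equiv), MeCN, 0 °C → rt; then 19 (5 equiv), 70 °C
Reagents that add atoms: N,N-dimethylmethyleneiminium iodide (Eschenmoser's salt), SMILES C=[N+](C)C.[I-]
Why: Mannich aminomethylation at the only free aromatic carbon of 18 followed by thermal loss of the amine as its hydroiodide gives ortho-quinone methide 21, which is captured through carbon by 19 in a Friedel–Crafts-type conjugate addition, the established way to unsymmetrical methylene-bridged acylphloroglucinols, and the excess of 19 holds back a second alkylation of ring B.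

Step 9
Reactants: 19 1-(2,4,6-trihydroxyphenyl)butan-1-one
Product: 24 2-butanoyl-3,5-dihydroxy-4,4-dimethylcyclohexa-2,5-dien-1-one (butyrylfilicinic acid), via monomethyl ketone 23 (not isolated)
Conditions: NaOMe, MeI (2.1 equiv), MeOH, 0 °C → rt; aq HCl
Reagents that add atoms: iodomethane, SMILES CI
Why: Dearomatising geminal C-methylation of an acylphloroglucinol anion is the classical entry to acylfilicinic acids, the second methyl group should enter at the already methylated and more nucleophilic carbon of 23, and limiting MeI to about two equivalents restrains tri- and tetramethylation.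

Step 10
Reactants: 24 butyrylfilicinic acid; 22 rings B–C–D trimer
Product: 27 target tetramer CNP0246352.0, via Mannich base hydroiodide 25 (not isolated), via methylidene trione 26 (not isolated)
Conditions: 24, CH2=NMe2+ I− (1.0 equiv), MeCN, 0 °C → rt; then 22 (1.0 equiv), THF–MeCN, rt → 40 °C
Reagents that add atoms: N,N-dimethylmethyleneiminium iodide (Eschenmoser's salt), SMILES C=[N+](C)C.[I-]
Why: Mannich reaction at the one enolic CH of 24 and elimination give alkylidene trione 26, a strong Michael acceptor that the last free carbon of ring B in 22 should attack near room temperature, so the most exchange-prone bridge (A–B) is made last and is exposed to neither heat nor base.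

Compound list
1 | 2-(2,4,6-trimethoxyphenyl)acetic acid | COc1cc(OC)c(CC(=O)O)c(OC)c1 | starting material
2 | methyl 2-(2,4,6-trimethoxyphenyl)acetate | COc1cc(OC)c(CC(=O)OC)c(OC)c1 | intermediate
3 | lithium 1,1-dibromo-3-(2,4,6-trimethoxyphenyl)prop-1-en-2-olate | COc1cc(OC)c(CC([O-])=C(Br)Br)c(OC)c1.[Li+] | intermediate
4 | lithium 3-(2,4,6-trimethoxyphenyl)prop-1-yn-1-olate | COc1cc(OC)c(CC#C[O-])c(OC)c1.[Li+] | intermediate
5 | triisopropyl{[3-(2,4,6-trimethoxyphenyl)prop-1-yn-1-yl]oxy}silane | COc1cc(OC)c(CC#CO[Si](C(C)C)(C(C)C)C(C)C)c(OC)c1 | intermediate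
6 | 1-ethoxyprop-1-yne | CCOC#CC | starting material
7 | acetyl chloride | CC(=O)Cl | starting material
8 | ketene (ethenone) | C=C=O | intermediate
9 | 3-ethoxy-2-methylcyclobut-2-en-1-one | CCOC1=C(C)C(=O)C1 | intermediate
10 | 3-ethoxy-2-methylbuta-1,3-dien-1-one (vinylketene) | C=C(OCC)C(C)=C=O | intermediate
11 | 4-(1-ethoxyethenyl)-4-methyl-3-(triisopropylsilyloxy)-2-(2,4,6-trimethoxybenzyl)cyclobut-2-en-1-one (racemic) | O=C1C(Cc2c(OC)cc(OC)cc2OC)=C(O[Si](C(C)C)(C(C)C)C(C)C)C1(C)C(=C)OCC | intermediate
12 | (3E)-5-ethoxy-4-methyl-3-(triisopropylsilyloxy)-2-(2,4,6-trimethoxybenzyl)hexa-1,3,5-trien-1-one (dienylketene, ketenyl and vinyl groups cis) | O=C=C(Cc1c(OC)cc(OC)cc1OC)/C(O[Si](C(C)C)(C(C)C)C(C)C)=C(C)\C(=C)OCC | intermediate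
13 | 5-ethoxy-4-methyl-3-(triisopropylsilyloxy)-2-(2,4,6-trimethoxybenzyl)cyclohexa-2,4-dien-1-one | O=C1CC(OCC)=C(C)C(O[Si](C(C)C)(C(C)C)C(C)C)=C1Cc1c(OC)cc(OC)cc1OC | intermediate
14 | 5-ethoxy-4-methyl-3-(triisopropylsilyloxy)-2-(2,4,6-trimethoxybenzyl)phenol | COc1cc(OC)c(Cc2c(O)cc(OCC)c(C)c2O[Si](C(C)C)(C(C)C)C(C)C)c(OC)c1 | intermediate
15 | 5-ethoxy-4-methyl-2-(2,4,6-trimethoxybenzyl)benzene-1,3-diol | COc1cc(OC)c(Cc2c(O)cc(OCC)c(C)c2O)c(OC)c1 | intermediate
16 | 1-[6-ethoxy-2,4-dihydroxy-5-methyl-3-(2,4,6-trimethoxybenzyl)phenyl]butan-1-one | COc1cc(OC)c(Cc2c(O)c(C(=O)CCC)c(OCC)c(C)c2O)c(OC)c1 | intermediate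
17 | 1-[3-(3-butanoyl-2,4,6-trimethoxybenzyl)-6-ethoxy-2,4-dihydroxy-5-methylphenyl]butan-1-one | CCCC(=O)c1c(OC)cc(OC)c(Cc2c(O)c(C(=O)CCC)c(OCC)c(C)c2O)c1OC | intermediate
18 | 1-[3-(3-butanoyl-2,4,6-trihydroxybenzyl)-2,4,6-trihydroxy-5-methylphenyl]butan-1-one (rings C–D dimer) | CCCC(=O)c1c(O)cc(O)c(Cc2c(O)c(C)c(O)c(C(=O)CCC)c2O)c1O | intermediate
19 | 1-(2,4,6-trihydroxyphenyl)butan-1-one (butyrylphloroglucinol) | CCCC(=O)c1c(O)cc(O)cc1O | starting material
20 | hydroiodide of 18 carrying CH2NMe2 on the free carbon of ring C | CCCC(=O)c1c(O)c(C[NH+](C)C)c(O)c(Cc2c(O)c(C)c(O)c(C(=O)CCC)c2O)c1O.[I-] | intermediate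
21 | ortho-quinone methide of ring C (exocyclic CH2 next to a ring C=O, ring D unchanged) | C=C1C(=O)C(Cc2c(O)c(C)c(O)c(C(=O)CCC)c2O)=C(O)C(C(=O)CCC)=C1O | intermediate
22 | rings B–C–D trimer: butyrylphloroglucinol (B) linked by CH2 to ring C of 18 | CCCC(=O)c1c(O)cc(O)c(Cc2c(O)c(Cc3c(O)c(C)c(O)c(C(=O)CCC)c3O)c(O)c(C(=O)CCC)c2O)c1O | intermediate
23 | 1-(2,4,6-trihydroxy-3-methylphenyl)butan-1-one | CCCC(=O)c1c(O)cc(O)c(C)c1O | intermediate
24 | 2-butanoyl-3,5-dihydroxy-4,4-dimethylcyclohexa-2,5-dien-1-one (butyrylfilicinic acid) | CCCC(=O)C1=C(O)C(C)(C)C(O)=CC1=O | intermediate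
25 | hydroiodide of 24 carrying CH2NMe2 on C-6 | CCCC(=O)C1=C(O)C(C)(C)C(O)=C(C[NH+](C)C)C1=O.[I-] | intermediate
26 | 2-butanoyl-3-hydroxy-4,4-dimethyl-6-methylidenecyclohex-2-ene-1,5-dione | CCCC(=O)C1=C(O)C(C)(C)C(=O)C(=C)C1=O | intermediate
27 | CNP0246352.0, tetramer A–CH2–B–CH2–C–CH2–D (achiral) | CCCC(=O)C1=C(O)C(C)(C)C(O)=C(Cc2c(O)c(Cc3c(O)c(Cc4c(O)c(C)c(O)c(C(=O)CCC)c4O)c(O)c(C(=O)CCC)c3O)c(O)c(C(=O)CCC)c2O)C1=O | target

Total step count: 10. Longest linear sequence: 8 (steps 1, 2, 4, 5, 6, 7, 8, 10).

Most likely to fail

Risk 1, the double acylation of step 6. Acid generated in the flask may protonate an ipso carbon of the very electron-rich diarylmethane and cleave or scramble the bridge. O-acylation of the ring D phenols may stall C-acylation, and partial loss of methyl groups may blur the product. The fallback sets out from 15 and comes back at 18, and it brings in both acyl groups by anionic instead of cationic chemistry.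
- Diol 15 is O-methylated (MeI, K2CO3, acetone) to 1-ethoxy-3,5-dimethoxy-2-methyl-4-(2,4,6-trimethoxybenzyl)benzene F1.
- NBS (2 equiv, MeCN, −20 °C) brominates the single free carbon of ring D and one of the two equivalent carbons of ring C, giving 1-bromo-2-ethoxy-4,6-dimethoxy-3-methyl-5-(3-bromo-2,4,6-trimethoxybenzyl)benzene F2.
- Bromine–lithium exchange (n-BuLi, THF, −78 °C) gives the dilithiated diarylmethane F3, which N-methoxy-N-methylbutanamide acylates to the fully etherified bis-ketone F4.
- BBr3 then removes all six alkyl groups to reach 18.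

Risk 2, the B–C coupling of step 8. A second quinone methide may alkylate the remaining carbon of ring B, 21 may trap itself, and liberated amine may start exchange of methylene bridges. The fallback sets out from 24 and 19, uses 20, and comes back at 27. The assembly changes from linear to convergent, so that ring B meets the valuable C–D unit only when it has a single free carbon left.
- Compound 24 is taken through 25 and 26 as in step 10, and 26 is trapped with an excess of cheap 19 to give the rings A–B dimer F5.
- Salt 20, formed from 18 as in the first half of step 8, is then warmed with F5 in the non-basic iodide medium.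
- Quinone methide 21 is captured at the one open carbon of ring B and gives 27 directly, which replaces the second half of step 8 and all of step 10.

Risk 3, the ynolate formation of step 2. The amide base or LiCHBr2 may enolise the arylacetate instead of adding to its carbonyl group, and the doubly activated CH2 of 4 may be deprotonated and isomerise towards an allene. The fallback sets out from 2 and comes back at 4, and it reaches the ynolate by oxidation of an acetylide instead of by rearrangement.
- i-Bu2AlH (CH2Cl2, −78 °C) reduces 2 to 2-(2,4,6-trimethoxyphenyl)acetaldehyde F6.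
- Ohira–Bestmann homologation (dimethyl (1-diazo-2-oxopropyl)phosphonate, K2CO3, MeOH) gives 1,3,5-trimethoxy-2-(prop-2-yn-1-yl)benzene F7.
- n-BuLi (THF, −78 °C) gives the lithium acetylide F8, which lithium tert-butyl peroxide (t-BuOOH, LiN(SiMe3)2) oxidises to ynolate 4.
- O-silylation with TIPSOTf then gives 5.

Further compounds
F1 | step 6 | 1-ethoxy-3,5-dimethoxy-2-methyl-4-(2,4,6-trimethoxybenzyl)benzene | COc1cc(OC)c(Cc2c(OC)cc(OCC)c(C)c2OC)c(OC)c1
F2 | step 6 | 1-bromo-2-ethoxy-4,6-dimethoxy-3-methyl-5-(3-bromo-2,4,6-trimethoxybenzyl)benzene | COc1cc(OC)c(Cc2c(OC)c(Br)c(OCC)c(C)c2OC)c(OC)c1Br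
F3 | step 6 | dilithiated diarylmethane (Li in place of both Br of F2) | COc1cc(OC)c(Cc2c(OC)c([Li])c(OCC)c(C)c2OC)c(OC)c1[Li]
F4 | step 6 | 1-[3-(3-butanoyl-2,4,6-trimethoxybenzyl)-6-ethoxy-2,4-dimethoxy-5-methylphenyl]butan-1-one | CCCC(=O)c1c(OC)cc(OC)c(Cc2c(OC)c(C(=O)CCC)c(OCC)c(C)c2OC)c1OC
F5 | step 8 | rings A–B dimer: butyrylfilicinic acid linked by CH2 to C-3 of butyrylphloroglucinol | CCCC(=O)C1=C(O)C(C)(C)C(O)=C(Cc2c(O)cc(O)c(C(=O)CCC)c2O)C1=O
F6 | step 2 | 2-(2,4,6-trimethoxyphenyl)acetaldehyde | COc1cc(OC)c(CC=O)c(OC)c1
F7 | step 2 | 1,3,5-trimethoxy-2-(prop-2-yn-1-yl)benzene | COc1cc(OC)c(CC#C)c(OC)c1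
F8 | step 2 | lithium acetylide of F7 | COc1cc(OC)c(CC#C[Li])c(OC)c1
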